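The route rests on cutting the ethylene link between its two CH2 groups: C8 (benzylic, on the guaiacyl ring) and C7 (on C6 of the oxane). C7 is β to the ring oxygen, so O1–C6–C7 is read as a terminal epoxide. A vanillyl Grignard reagent opens an (R)-epichlorohydrin-derived oxirane at its CH2, forging C7–C8 by strain release, while the epoxide oxygen and stereocentre become O1 and C6. The precursor is an acyclic, dithiane-masked 2-silyloxy-4-keto-6,7-epoxide assembled by a three-component dithiane linchpin coupling. C2 and C4 are then set from C6 by thermodynamic benzylic ring closure and equatorial hydride delivery.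

Key step: step 4

Remark: atom labels are oxane O1, C2 (aryl), C4 (OH), C6, then C7 and C8 for the side-chain CH2 groups; compounds 8–10 and 12 are assumed to be carried as mixtures of epimers at the benzylic silyloxy carbon (racemic 4), because that centre is ionised and reset in step 5.

Step 1
Reactants: 1 4-(benzyloxy)-3-methoxybenzyl alcohol
Product: 2 4-(benzyloxy)-3-methoxybenzyl chloride
Conditions: SOCl2, CH2Cl2, 0 °C → rt; used crude
Reagents that add atoms: thionyl chloride, O=S(Cl)Cl
Why: Deoxychlorination via the alkyl chlorosulfite is fast for this electron-rich benzylic alcohol, and no stereocentre is involved.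

Step 2
Reactants: 3 4-(benzyloxy)-3-methoxybenzaldehyde
Product: 4 rac-2-[4-(benzyloxy)-3-methoxyphenyl]oxirane
Conditions: Me3S+ I−, KOH, MeCN, trace H2O, 60 °C; basic work-up, no chromatography
Reagents that add atoms: trimethylsulfonium iodide, C[S+](C)C.[I-]
Why: Corey–Chaykovsky epoxidation (ylide addition, betaine closure); the new benzylic centre is left racemic on purpose because it is reset in step 5.

Step 3
Reactants: 5 2-(tert-butyldimethylsilyl)-1,3-dithiane; 4 rac-2-[4-(benzyloxy)-3-methoxyphenyl]oxirane; 6 (R)-epichlorohydrin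
Product: 10 tert-butyl{1-[4-(benzyloxy)-3-methoxyphenyl]-2-{2-[(2R)-oxiran-2-ylmethyl]-1,3-dithian-2-yl}ethoxy}dimethylsilane (both epimers at the silyloxy carbon), via lithiated silyl dithiane 7 (not isolated), via first lithium alkoxide 8 (not isolated), via chlorohydrin lithium alkoxide 9 (not isolated)
Conditions: t-BuLi, Et2O, −78 → −45 °C; 4, Et2O, −78 → −25 °C; 6, THF/HMPA, −78 °C → rt
Reagents that add atoms: none
Why: Dithiane linchpin (anion relay) coupling: 7 opens 4 at its CH2, HMPA triggers the 1,4-Brook rearrangement of 8, the regenerated dithiane anion opens 6 at its ring CH2 and alkoxide 9 closes onto CH2Cl, so the purchased stereocentre is never touched and reappears as the (R)-oxirane.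

Step 4
Reactants: 2 4-(benzyloxy)-3-methoxybenzyl chloride; 10 the (R)-oxirane from step 3
Product: 12 (2S)-4-[4-(benzyloxy)-3-methoxyphenyl]-1-{2-[2-[4-(benzyloxy)-3-methoxyphenyl]-2-[(tert-butyldimethylsilyl)oxy]ethyl]-1,3-dithian-2-yl}butan-2-ol (both epimers at the silyloxy carbon), via benzylic Grignard reagent 11 (not isolated)
Conditions: 2, Mg, THF, 0 °C (slow addition); then 10, CuI (10 mol %), THF, −40 → 0 °C; aq NH4Cl
Reagents that add atoms: none
Why: The benzylic organomagnesium 11 is transmetallated to a cuprate that attacks the unsubstituted oxirane carbon C7 of 10 in an SN2 fashion, the strain of the three-membered ring driving formation of the C7–C8 bond and releasing the C6 alkoxide that later becomes O1. The closest known reaction type is the copper-catalysed opening of monosubstituted epoxides by Grignard reagents, benzylic ones included. No ring is closed in this step. No new stereocentre is formed: the C6–O bond is never broken, so C6 keeps the configuration bought with (R)-epichlorohydrin and reads (S) in 12 only because the CIP priorities change. The step needs regioselectivity for the CH2 terminus, secured by the steric contrast with the secondary oxirane carbon bearing the neopentyl-like dithianylmethyl group, and chemoselectivity, secured because thioketal, silyl ether and benzyl ethers are inert to the cuprate at −40 to 0 °C. Wurtz homocoupling of 2 is the competing process and is held down by slow addition to excess magnesium and by using 11 in excess.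

Step 5
Reactants: 12 the (2S)-alcohol from step 4
Product: 13 (2S,6S)-2-[4-(benzyloxy)-3-methoxyphenyl]-6-{2-[4-(benzyloxy)-3-methoxyphenyl]ethyl}oxan-4-one propane-1,3-diyl dithioketal (2,6-cis; a 9-oxa-1,5-dithiaspiro[5.5]undecane)
Conditions: TsOH·H2O (10 mol %), CH2Cl2, 0 °C → rt
Reagents that add atoms: none
Why: Acid-catalysed SN1 cycloetherification: loss of silanol gives a benzylic cation stabilised by the para-benzyloxy group, the C6 hydroxyl closes the six-membered ring, and reversible ionisation funnels both epimers to the 2,6-cis oxane (2S) with aryl and side chain equatorial, an axial aryl being penalised by the axial sulfur of the spiro-dithiane.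

Step 6
Reactants: 13 the spiro-dithioketal from step 5
Product: 14 (2S,6S)-2-[4-(benzyloxy)-3-methoxyphenyl]-6-{2-[4-(benzyloxy)-3-methoxyphenyl]ethyl}oxan-4-one (2,6-cis)
Conditions: MeI, CaCO3, MeCN/H2O (9:1), 45 °C
Reagents that add atoms: water, O
Why: Alkylative dithioketal hydrolysis (S-methylation, then hydrolysis of the sulfonium) under buffered, non-oxidising conditions that spare the electron-rich arenes and the benzylic C2–O1 bond; no stereocentre is affected.

Step 7
Reactants: 14 the 2,6-cis oxan-4-one from step 6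
Product: 15 (2S,4S,6S)-2-[4-(benzyloxy)-3-methoxyphenyl]-6-{2-[4-(benzyloxy)-3-methoxyphenyl]ethyl}oxan-4-ol
Conditions: L-Selectride, THF, −78 °C; H2O quench
Reagents that add atoms: none
Why: Diastereoselective ketone reduction with a bulky trialkylborohydride: hydride enters the diequatorial chair from the equatorial direction, giving the axial C4 alcohol (4S), trans to both ring substituents.

Step 8
Reactants: 15 the dibenzyl ether from step 7
Product: 16 (2S,4S,6S)-2-(4-hydroxy-3-methoxyphenyl)-6-[2-(4-hydroxy-3-methoxyphenyl)ethyl]oxan-4-ol (target)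
Conditions: H2 (1 atm), 10 % Pd/C, EtOAc, rt, monitored
Reagents that add atoms: none
Why: Catalytic hydrogenolysis of the two aryl benzyl ethers, which should cleave far faster than the cyclic benzylic C2–O1 bond under neutral conditions in ethyl acetate.

Compound list
1 | 4-(benzyloxy)-3-methoxybenzyl alcohol | COc1cc(CO)ccc1OCc1ccccc1 | starting material
2 | 4-(benzyloxy)-3-methoxybenzyl chloride | COc1cc(CCl)ccc1OCc1ccccc1 | intermediate
3 | 4-(benzyloxy)-3-methoxybenzaldehyde (O-benzylvanillin) | COc1cc(C=O)ccc1OCc1ccccc1 | starting material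
4 | rac-2-[4-(benzyloxy)-3-methoxyphenyl]oxirane | COc1cc(C2CO2)ccc1OCc1ccccc1 | intermediate
5 | 2-(tert-butyldimethylsilyl)-1,3-dithiane | CC(C)(C)[Si](C)(C)C1SCCCS1 | starting material
6 | (R)-epichlorohydrin, (2R)-2-(chloromethyl)oxirane | ClC[C@H]1CO1 | starting material
7 | 2-lithio-2-(tert-butyldimethylsilyl)-1,3-dithiane | [Li]C1([Si](C)(C)C(C)(C)C)SCCCS1 | intermediate (not isolated)
8 | lithium 1-[4-(benzyloxy)-3-methoxyphenyl]-2-[2-(tert-butyldimethylsilyl)-1,3-dithian-2-yl]ethan-1-olate (racemic) | COc1cc(C([O-])CC2([Si](C)(C)C(C)(C)C)SCCCS2)ccc1OCc1ccccc1.[Li+] | intermediate (not isolated)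
9 | lithium (2R)-1-{2-[2-[4-(benzyloxy)-3-methoxyphenyl]-2-[(tert-butyldimethylsilyl)oxy]ethyl]-1,3-dithian-2-yl}-3-chloropropan-2-olate (both epimers at the silyloxy carbon) | COc1cc(C(O[Si](C)(C)C(C)(C)C)CC2(C[C@@H]([O-])CCl)SCCCS2)ccc1OCc1ccccc1.[Li+] | intermediate (not isolated)
10 | tert-butyl{1-[4-(benzyloxy)-3-methoxyphenyl]-2-{2-[(2R)-oxiran-2-ylmethyl]-1,3-dithian-2-yl}ethoxy}dimethylsilane (both epimers at the silyloxy carbon) | COc1cc(C(O[Si](C)(C)C(C)(C)C)CC2(C[C@@H]3CO3)SCCCS2)ccc1OCc1ccccc1 | intermediate
11 | [4-(benzyloxy)-3-methoxybenzyl]magnesium chloride | COc1cc(C[Mg]Cl)ccc1OCc1ccccc1 | intermediate (not isolated)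
12 | (2S)-4-[4-(benzyloxy)-3-methoxyphenyl]-1-{2-[2-[4-(benzyloxy)-3-methoxyphenyl]-2-[(tert-butyldimethylsilyl)oxy]ethyl]-1,3-dithian-2-yl}butan-2-ol (both epimers at the silyloxy carbon) | COc1cc(C(O[Si](C)(C)C(C)(C)C)CC2(C[C@@H](O)CCc3ccc(OCc4ccccc4)c(OC)c3)SCCCS2)ccc1OCc1ccccc1 | intermediate
13 | (2S,6S)-2-[4-(benzyloxy)-3-methoxyphenyl]-6-{2-[4-(benzyloxy)-3-methoxyphenyl]ethyl}oxan-4-one propane-1,3-diyl dithioketal (2,6-cis) | COc1cc(CC[C@H]2CC3(SCCCS3)C[C@@H](c4ccc(OCc5ccccc5)c(OC)c4)O2)ccc1OCc1ccccc1 | intermediate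
14 | (2S,6S)-2-[4-(benzyloxy)-3-methoxyphenyl]-6-{2-[4-(benzyloxy)-3-methoxyphenyl]ethyl}oxan-4-one (2,6-cis) | COc1cc(CC[C@H]2CC(=O)C[C@@H](c3ccc(OCc4ccccc4)c(OC)c3)O2)ccc1OCc1ccccc1 | intermediate
15 | (2S,4S,6S)-2-[4-(benzyloxy)-3-methoxyphenyl]-6-{2-[4-(benzyloxy)-3-methoxyphenyl]ethyl}oxan-4-ol | COc1cc(CC[C@H]2C[C@H](O)C[C@@H](c3ccc(OCc4ccccc4)c(OC)c3)O2)ccc1OCc1ccccc1 | intermediate
16 | (2S,4S,6S)-2-(4-hydroxy-3-methoxyphenyl)-6-[2-(4-hydroxy-3-methoxyphenyl)ethyl]oxan-4-ol | COc1cc(CC[C@H]2C[C@H](O)C[C@@H](c3ccc(O)c(OC)c3)O2)ccc1O | target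

Total step count: 8. Longest linear sequence: 7 steps (steps 2–8, from 3 to 16); step 1 is a one-step side branch that feeds the convergent step 4.

Steps most likely to fail

Step 3. Control over the timing of the silyl migration may be lost (Brook shift before 4 is consumed, so that the first epoxide alkylates twice), or the relay may stall after the first alkylation. The fallback gives up the one-pot relay for stepwise alkylation, silylation and alkylation. It sets out from 4, which is opened at its CH2 by 2-lithio-1,3-dithiane (1,3-dithiane, n-BuLi, THF, −30 °C) to give rac-1-[4-(benzyloxy)-3-methoxyphenyl]-2-(1,3-dithian-2-yl)ethan-1-ol F1. Silylation (TBSCl, imidazole, DMF) gives the tert-butyldimethylsilyl ether F2. A second lithiation (t-BuLi, THF/HMPA, −78 °C) and alkylation with 6, again by ring opening and reclosure, comes back to the route at 10.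

Step 4. Formation of the electron-rich benzylic Grignard reagent may be eroded by Wurtz homocoupling, and the dithiane sulfur atoms may bind copper and slow the transfer, leaving unreacted epoxide or halohydrin. The fallback forms the same C7–C8 bond with a sulfone-stabilised benzylic carbanion and removes the activating group afterwards. It sets out from 2, which with sodium benzenesulfinate (DMF, rt) gives 4-(benzyloxy)-3-methoxybenzyl phenyl sulfone F3. Its lithio derivative (n-BuLi, THF/DMPU, −78 °C → rt) opens 10 at the oxirane CH2 to give the γ-hydroxy sulfone F4, a mixture of diastereomers at the sulfonyl and silyloxy carbons. Reductive desulfonylation (Mg, MeOH, rt) comes back to the route at 12.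

Step 5. After ionisation the benzylic cation may lose a proton to give the styrene, or be captured intermolecularly by an electron-rich arene, and the kinetic mixture of C2 epimers may not equilibrate fully. The fallback replaces cation capture by conjugate addition. It sets out from 12, whose dithiane is hydrolysed first (MeI, CaCO3, MeCN/H2O) to give (5S)-1,7-bis[4-(benzyloxy)-3-methoxyphenyl]-1-[(tert-butyldimethylsilyl)oxy]-5-hydroxyheptan-3-one F5. Acid (Amberlyst-15, CH2Cl2, rt) eliminates the silanol to give (1E,5S)-1,7-bis[4-(benzyloxy)-3-methoxyphenyl]-5-hydroxyhept-1-en-3-one F6. The hydroxyl of F6 then adds in a 6-endo oxa-Michael reaction under thermodynamic control, which should give the 2,6-cis ketone and comes back to the route at 14, skipping step 6.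

Further compounds
F1 | step 3 | rac-1-[4-(benzyloxy)-3-methoxyphenyl]-2-(1,3-dithian-2-yl)ethan-1-ol | COc1cc(C(O)CC2SCCCS2)ccc1OCc1ccccc1
F2 | step 3 | rac-tert-butyl{1-[4-(benzyloxy)-3-methoxyphenyl]-2-(1,3-dithian-2-yl)ethoxy}dimethylsilane | COc1cc(C(O[Si](C)(C)C(C)(C)C)CC2SCCCS2)ccc1OCc1ccccc1
F3 | step 4 | 4-(benzyloxy)-3-methoxybenzyl phenyl sulfone | COc1cc(CS(=O)(=O)c2ccccc2)ccc1OCc1ccccc1
F4 | step 4 | (2S)-4-(benzenesulfonyl)-4-[4-(benzyloxy)-3-methoxyphenyl]-1-{2-[2-[4-(benzyloxy)-3-methoxyphenyl]-2-[(tert-butyldimethylsilyl)oxy]ethyl]-1,3-dithian-2-yl}butan-2-ol (mixture at the sulfonyl and silyloxy carbons) | COc1cc(C(O[Si](C)(C)C(C)(C)C)CC2(C[C@@H](O)CC(c3ccc(OCc4ccccc4)c(OC)c3)S(=O)(=O)c5ccccc5)SCCCS2)ccc1OCc1ccccc1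
F5 | step 5 | (5S)-1,7-bis[4-(benzyloxy)-3-methoxyphenyl]-1-[(tert-butyldimethylsilyl)oxy]-5-hydroxyheptan-3-one (both epimers at C1) | COc1cc(C(O[Si](C)(C)C(C)(C)C)CC(=O)C[C@@H](O)CCc2ccc(OCc3ccccc3)c(OC)c2)ccc1OCc1ccccc1
F6 | step 5 | (1E,5S)-1,7-bis[4-(benzyloxy)-3-methoxyphenyl]-5-hydroxyhept-1-en-3-one | COc1cc(/C=C/C(=O)C[C@@H](O)CCc2ccc(OCc3ccccc3)c(OC)c2)ccc1OCc1ccccc1
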